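**Strategy.** The flavonol core is cut at the C3–C4 bond of ring C: the C3 hydroxyl and C4 carbonyl are the enol form of a 1,2-dione, one oxidation level above an acyloin. A carbene-catalysed intramolecular benzoin reaction joins the two formyl carbons of a racemic dialdehyde, forming C3–C4 and closing ring C as a 3-hydroxychroman-4-one in one operation; oxidation then gives the flavonol. The precursor is a ring A benzaldehyde (future C4) whose ortho oxygen O1 carries a CH(4-methoxyphenyl)CHO unit (C2, C3), with the 7-O-prenyl ether already in place and O5 masked as a fluoride-labile SEM acetal, so that no acid ever meets the prenyl ether.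

Key step: step 7

Remarks on the chemistry:
- The target is achiral. Every intermediate with a stereocentre is racemic, and cis/trans mixtures at C2/C3 are carried on because step 8 erases both centres; the SMILES therefore carry no stereodescriptors.
- Flavone numbering is used for ring atoms (ring A benzo, ring C pyranone, ring B anisyl). SEM = 2-(trimethylsilyl)ethoxymethyl; prenyl = 3-methylbut-2-en-1-yl.

Step 1
Reactants: 1 2,4,6-trihydroxybenzaldehyde; 2 prenyl bromide (1-bromo-3-methylbut-2-ene)
Product: 3 2,6-dihydroxy-4-[(3-methylbut-2-en-1-yl)oxy]benzaldehyde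
Conditions: K2CO3 (1.0 equiv), acetone, 40 °C
Reagents that add atoms: none
Why: Williamson etherification: the 4-hydroxyl, para to the formyl group and the only one not held in a hydrogen bond to it, is the most acidic and most nucleophilic, so one equivalent each of base and bromide should alkylate it selectively.

Step 2
Reactants: 3 2,6-dihydroxy-4-[(3-methylbut-2-en-1-yl)oxy]benzaldehyde
Product: 4 2-hydroxy-4-[(3-methylbut-2-en-1-yl)oxy]-6-{[2-(trimethylsilyl)ethoxy]methoxy}benzaldehyde
Conditions: SEMCl (1.05 equiv), i-Pr2NEt, CH2Cl2, 0 °C to rt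
Reagents that add atoms: 2-(trimethylsilyl)ethoxymethyl chloride (SEMCl), C[Si](C)(C)CCOCCl
Why: Base-mediated O-alkylation with an alpha-chloro ether (SEM acetal formation): the two hydroxyls are equivalent by symmetry, and once one is capped the other is locked in a hydrogen bond to the formyl group and should stay free.

Step 3
Reactants: 5 methyl (4-methoxyphenyl)acetate
Product: 6 methyl 2-bromo-2-(4-methoxyphenyl)acetate (racemic)
Conditions: NBS (1.05 equiv), AIBN (cat.), PhCF3, 85 °C
Reagents that add atoms: N-bromosuccinimide (NBS), O=C1CCC(=O)N1Br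
Why: Wohl–Ziegler radical bromination at the only C–H that is both benzylic and alpha to the ester carbonyl, the non-polar solvent disfavouring ionic bromination of the anisole ring; the new stereocentre forms through a planar radical and is racemic.

Step 4
Reactants: 4 2-hydroxy-4-[(3-methylbut-2-en-1-yl)oxy]-6-{[2-(trimethylsilyl)ethoxy]methoxy}benzaldehyde; 6 methyl 2-bromo-2-(4-methoxyphenyl)acetate (racemic)
Product: 7 methyl 2-[2-formyl-5-[(3-methylbut-2-en-1-yl)oxy]-3-{[2-(trimethylsilyl)ethoxy]methoxy}phenoxy]-2-(4-methoxyphenyl)acetate (racemic)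
Conditions: K2CO3 (1.5 equiv), DMF, 0 °C to rt
Reagents that add atoms: none
Why: Williamson etherification: the phenoxide of 4 displaces the doubly activated secondary bromide by SN2 at room temperature, mild enough that the product should not close by aldol addition onto its formyl group; the stereocentre (future C2) stays racemic.

Step 5
Reactants: 7 methyl 2-[2-formyl-5-[(3-methylbut-2-en-1-yl)oxy]-3-{[2-(trimethylsilyl)ethoxy]methoxy}phenoxy]-2-(4-methoxyphenyl)acetate (racemic)
Product: 8 2-[2-(hydroxymethyl)-5-[(3-methylbut-2-en-1-yl)oxy]-3-{[2-(trimethylsilyl)ethoxy]methoxy}phenoxy]-2-(4-methoxyphenyl)ethan-1-ol (racemic)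
Conditions: LiAlH4 (1.5 equiv), THF, 0 °C; then H2O, aq. NaOH
Reagents that add atoms: none
Why: LiAlH4 reduction takes both the ester and the aldehyde to primary alcohols, while the aryl ethers, the SEM acetal and the isolated alkene are inert to hydride; no stereocentre is touched.

Step 6
Reactants: 8 2-[2-(hydroxymethyl)-5-[(3-methylbut-2-en-1-yl)oxy]-3-{[2-(trimethylsilyl)ethoxy]methoxy}phenoxy]-2-(4-methoxyphenyl)ethan-1-ol (racemic)
Product: 9 2-[1-(4-methoxyphenyl)-2-oxoethoxy]-4-[(3-methylbut-2-en-1-yl)oxy]-6-{[2-(trimethylsilyl)ethoxy]methoxy}benzaldehyde (racemic)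
Conditions: Dess–Martin periodinane (2.6 equiv), pyridine, CH2Cl2, 0 °C to rt; crude 9 used at once
Reagents that add atoms: none
Why: Dess–Martin oxidation converts both primary alcohols into aldehydes without over-oxidation, the pyridine buffer keeping acetic acid away from the prenyl ether and from the enolizable alpha-aryloxy aldehyde, which is taken on at once without chromatography.

Step 7
Reactants: 9 2-[1-(4-methoxyphenyl)-2-oxoethoxy]-4-[(3-methylbut-2-en-1-yl)oxy]-6-{[2-(trimethylsilyl)ethoxy]methoxy}benzaldehyde (racemic)
Product: 10 3-hydroxy-2-(4-methoxyphenyl)-7-[(3-methylbut-2-en-1-yl)oxy]-5-{[2-(trimethylsilyl)ethoxy]methoxy}chroman-4-one (racemic; cis/trans mixture)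
Conditions: 3-benzyl-5-(2-hydroxyethyl)-4-methylthiazolium chloride (20 mol%), Et3N (30 mol%), degassed EtOH (0.02 M), 60 °C, Ar
Reagents that add atoms: none
Why: Et3N frees the thiazol-2-ylidene, which adds to a formyl group; proton transfer gives a Breslow intermediate (an acyl anion equivalent) that attacks the other formyl carbon, and a second proton transfer with loss of the carbene releases the ketol. The closest known reaction type is the thiazolium-catalysed intramolecular benzoin (acyloin) cyclization of dialdehydes and of 2-(2-oxoalkoxy)benzaldehydes to 3-hydroxychroman-4-ones. Ring C closes in 6-exo-trig mode through the new C3–C4 bond. The new C3 stereocentre is not under reagent control: only the existing racemic C2 centre biases it (trans should prevail after base equilibration), and both centres are erased in step 8. Either formyl group may serve as the donor, because the two regioisomeric ketols share one enediol and the reversible benzoin step should funnel the mixture to the aryl-conjugated C4 ketone, any 4-hydroxy-3-ketone left over converging in step 8. The selectivity needed is ring closure ahead of loss of the ring A aryloxide from a C3-centred Breslow intermediate (internal redox to an aryl ester), of 5-exo aldol attack of the C2 enol on the ring A aldehyde and of intermolecular reactions; the ortho placing of the two formyl groups (six-membered transition state), an electron-rich aryloxide that is a much poorer leaving group than the halides or carboxylates such redox paths need, an N-alkyl thiazolylidene in place of redox-prone N-aryl triazolylidenes, substoichiometric weak base and high dilution should secure it.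

Step 8
Reactants: 10 3-hydroxy-2-(4-methoxyphenyl)-7-[(3-methylbut-2-en-1-yl)oxy]-5-{[2-(trimethylsilyl)ethoxy]methoxy}chroman-4-one (racemic; cis/trans mixture)
Product: 12 3-hydroxy-2-(4-methoxyphenyl)-7-[(3-methylbut-2-en-1-yl)oxy]-5-{[2-(trimethylsilyl)ethoxy]methoxy}-4H-chromen-4-one, via chromane-3,4-dione keto tautomer 11 (not isolated)
Conditions: Cu(OAc)2 (2.2 equiv), pyridine/MeOH, 50 °C, Ar; aqueous EDTA wash
Reagents that add atoms: none
Why: Fehling-type oxidation of an alpha-ketol: the enediolate bound to divalent copper gives up two electrons in one-electron steps (two equivalents of Cu(OAc)2 end as monovalent CuOAc), and the resulting 3,4-dione enolizes toward C2 to the aromatic 3-hydroxy-4-pyranone, which erases both stereocentres and would also collect any regioisomeric ketol.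

Step 9
Reactants: 12 3-hydroxy-2-(4-methoxyphenyl)-7-[(3-methylbut-2-en-1-yl)oxy]-5-{[2-(trimethylsilyl)ethoxy]methoxy}-4H-chromen-4-one
Product: 13 3,5-dihydroxy-2-(4-methoxyphenyl)-7-[(3-methylbut-2-en-1-yl)oxy]-4H-chromen-4-one
Conditions: Bu4NF (4 equiv), THF, 50 °C, Ar; then aq. NH4Cl
Reagents that add atoms: none
Why: Fluoride-induced SEM cleavage: attack at silicon triggers loss of ethene and then of formaldehyde to leave the O5 phenoxide, so that no acid is present to ionize the aryl prenyl ether, and the product is protonated on work-up.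

**Compound list**

1 | 2,4,6-trihydroxybenzaldehyde | O=Cc1c(O)cc(O)cc1O | starting material
2 | prenyl bromide (1-bromo-3-methylbut-2-ene) | CC(C)=CCBr | starting material
3 | 2,6-dihydroxy-4-[(3-methylbut-2-en-1-yl)oxy]benzaldehyde | CC(C)=CCOc1cc(O)c(C=O)c(O)c1 | intermediate
4 | 2-hydroxy-4-[(3-methylbut-2-en-1-yl)oxy]-6-{[2-(trimethylsilyl)ethoxy]methoxy}benzaldehyde | CC(C)=CCOc1cc(O)c(C=O)c(OCOCC[Si](C)(C)C)c1 | intermediate
5 | methyl (4-methoxyphenyl)acetate | COC(=O)Cc1ccc(OC)cc1 | starting material
6 | methyl 2-bromo-2-(4-methoxyphenyl)acetate (racemic) | COC(=O)C(Br)c1ccc(OC)cc1 | intermediate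
7 | methyl 2-[2-formyl-5-[(3-methylbut-2-en-1-yl)oxy]-3-{[2-(trimethylsilyl)ethoxy]methoxy}phenoxy]-2-(4-methoxyphenyl)acetate (racemic) | COC(=O)C(Oc1cc(OCC=C(C)C)cc(OCOCC[Si](C)(C)C)c1C=O)c1ccc(OC)cc1 | intermediate
8 | 2-[2-(hydroxymethyl)-5-[(3-methylbut-2-en-1-yl)oxy]-3-{[2-(trimethylsilyl)ethoxy]methoxy}phenoxy]-2-(4-methoxyphenyl)ethan-1-ol (racemic) | OCC(Oc1cc(OCC=C(C)C)cc(OCOCC[Si](C)(C)C)c1CO)c1ccc(OC)cc1 | intermediate
9 | 2-[1-(4-methoxyphenyl)-2-oxoethoxy]-4-[(3-methylbut-2-en-1-yl)oxy]-6-{[2-(trimethylsilyl)ethoxy]methoxy}benzaldehyde (racemic) | O=CC(Oc1cc(OCC=C(C)C)cc(OCOCC[Si](C)(C)C)c1C=O)c1ccc(OC)cc1 | intermediate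
10 | 3-hydroxy-2-(4-methoxyphenyl)-7-[(3-methylbut-2-en-1-yl)oxy]-5-{[2-(trimethylsilyl)ethoxy]methoxy}chroman-4-one (racemic, cis/trans mixture) | COc1ccc(cc1)C1Oc2cc(OCC=C(C)C)cc(OCOCC[Si](C)(C)C)c2C(=O)C1O | intermediate
11 | 2-(4-methoxyphenyl)-7-[(3-methylbut-2-en-1-yl)oxy]-5-{[2-(trimethylsilyl)ethoxy]methoxy}chromane-3,4-dione (racemic, not isolated) | COc1ccc(cc1)C1Oc2cc(OCC=C(C)C)cc(OCOCC[Si](C)(C)C)c2C(=O)C1=O | intermediate
12 | 3-hydroxy-2-(4-methoxyphenyl)-7-[(3-methylbut-2-en-1-yl)oxy]-5-{[2-(trimethylsilyl)ethoxy]methoxy}-4H-chromen-4-one | COc1ccc(cc1)-c1oc2cc(OCC=C(C)C)cc(OCOCC[Si](C)(C)C)c2c(=O)c1O | intermediate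
13 | 3,5-dihydroxy-2-(4-methoxyphenyl)-7-[(3-methylbut-2-en-1-yl)oxy]-4H-chromen-4-one | COc1ccc(-c2oc3cc(OCC=C(C)C)cc(O)c3c(=O)c2O)cc1 | target

**Step count.** Total: 9 steps. Longest linear sequence: 8 steps (steps 1, 2, 4, 5, 6, 7, 8, 9 from compound 1); step 3 is a one-step side branch that joins at step 4.

**Steps most likely to fail**

1. Step 7. The C3-centred Breslow intermediate may expel the ring A aryloxide and end in acyl transfer, or the base may drive aldol closure to a dihydrobenzofuran, before the six-membered ring forms. The fallback makes the same C3–C4 bond reductively and sets out from 9. SmI2 (divalent samarium; THF, t-BuOH, −78 °C) should couple the two formyl groups in an intramolecular pinacol reaction to give 2-(4-methoxyphenyl)-7-[(3-methylbut-2-en-1-yl)oxy]-5-{[2-(trimethylsilyl)ethoxy]methoxy}chromane-3,4-diol F1 as a racemic diastereomer mixture. A double Swern oxidation of F1 (DMSO, (CF3CO)2O, then Et3N, CH2Cl2, −78 °C) should then give dione 11, which enolizes to 12, where the route resumes at step 9.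

2. Step 1. The ambident phloroglucinol phenoxide may be alkylated on ring carbon, or a second prenyl group may enter at an ortho hydroxyl. The fallback sets out from 1 and returns at 3: a Mitsunobu etherification with 3-methylbut-2-en-1-ol (PPh3, DIAD, THF, 0 °C) works without a free phenoxide and should engage only the most acidic, non-chelated 4-hydroxyl. It makes no new compound (F0).

3. Step 4. Alkylation of the chelated, hindered phenoxide may be slower than decomposition of the labile bromide 6, or base may close ester 7 onto its own formyl group. The fallback forms the same ether under neutral conditions, sets out from 4 and returns at 7. Commercial 4-methoxymandelic acid is esterified (MeI, KHCO3, DMF, rt) to methyl 2-hydroxy-2-(4-methoxyphenyl)acetate F2. A Mitsunobu reaction of F2 with phenol 4 (PPh3, DIAD, THF, 0 °C to rt) should then give 7, the ester-flanked carbinol reacting by SN2.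

**Further compounds**

F1 | step 7 | 2-(4-methoxyphenyl)-7-[(3-methylbut-2-en-1-yl)oxy]-5-{[2-(trimethylsilyl)ethoxy]methoxy}chromane-3,4-diol (racemic, diastereomer mixture) | COc1ccc(cc1)C1Oc2cc(OCC=C(C)C)cc(OCOCC[Si](C)(C)C)c2C(O)C1O
F0 | step 1 | none | none
F2 | step 4 | methyl 2-hydroxy-2-(4-methoxyphenyl)acetate (racemic) | COC(=O)C(O)c1ccc(OC)cc1
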